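**Retrosynthetic overview**

1. Target 38 ⇐ exo-selective formaldehyde aldol at C16 and desilylation of tetracyclic keto lactone 35.
2. 35 ⇐ nickel-catalysed reductive annulation of alkylidene β-keto lactone 33: C9–C11 (radical conjugate addition) and C8–C14 (enolate alkylation) close rings C and D together.
3. 33 ⇐ acetoacetylation and Knoevenagel lactonisation joining fragment A (17, ring A) and fragment B (29, chiral β-keto ester).
4. 17 ⇐ 4,4-dimethylcyclohexadienone by Rh-catalysed desymmetrising vinylation (C5), then two α′-functionalisations at C10; 29 ⇐ desymmetrised 3-(chloromethyl)glutaric anhydride (C13).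
5. Ring order: ring A (step 1) → lactone ring (step 16) → rings C and D (step 17).

Assumption: ent-kaurane atom numbers (C1–C20) are used to describe late intermediates, and the sense of induction of Rh/(R)-BINAP and of (DHQD)2AQN follows the published models (otherwise the antipodal ligand or pseudo-enantiomeric catalyst is used).

**Fragment A (steps 1–7)**

Step 1
Reactants: 1 2-methylpropanal; 2 but-3-en-2-one
Product: 4 4,4-dimethylcyclohex-2-en-1-one, via keto aldehyde 3 (not isolated)
Conditions: conc. H2SO4 (cat.), benzene, reflux, Dean–Stark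
Reagents that add atoms: none
Why: Acid-catalysed Robinson annulation (Michael addition, then intramolecular aldol condensation) is the standard route to this enone; no stereocentre is formed.

Step 2
Reactants: 4 4,4-dimethylcyclohex-2-en-1-one
Product: 5 4,4-dimethylcyclohexa-2,5-dien-1-one
Conditions: DDQ (1.2 equiv), 1,4-dioxane, reflux
Reagents that add atoms: none
Why: DDQ dehydrogenation of the enone through its dienol gives the cross-conjugated dienone, which cannot aromatise because C4 is quaternary.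

Step 3
Reactants: 5 4,4-dimethylcyclohexa-2,5-dien-1-one (2 equiv); 6 potassium ethenyltrifluoroborate
Product: 7 (5R)-5-ethenyl-4,4-dimethylcyclohex-2-en-1-one
Conditions: [Rh(cod)2]BF4 (3 mol %), (R)-BINAP (3.3 mol %), toluene/H2O, 100 °C
Reagents that add atoms: none
Why: Hayashi–Miyaura rhodium-catalysed asymmetric 1,4-addition desymmetrises the dienone; (R)-BINAP selects the enone face as in the cyclohexenone model and sets C5 as R, and the excess of 5 limits a second addition.

Step 4
Reactants: 7 (5R)-5-ethenyl-4,4-dimethylcyclohex-2-en-1-one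
Product: 9 (5S)-5-(hydroxymethyl)-4,4-dimethylcyclohex-2-en-1-one, via aldehyde 8 (not isolated)
Conditions: O3 (1.0 equiv), CH2Cl2/MeOH, −78 °C; then NaBH4, −78 °C; AcOH quench
Reagents that add atoms: ozone, [O-][O+]=O
Why: Ozonolysis with reductive work-up; ozone cleaves the electron-rich vinyl group faster than the conjugated ring alkene, and borohydride at −78 °C reduces the aldehyde (not the enone) before it can enolise, so C5 is untouched (the descriptor changes only by priority).

Step 5
Reactants: 9 (5S)-5-(hydroxymethyl)-4,4-dimethylcyclohex-2-en-1-one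
Product: 10 (5S)-5-({[tert-butyl(diphenyl)silyl]oxy}methyl)-4,4-dimethylcyclohex-2-en-1-one
Conditions: TBDPSCl, imidazole, DMF, rt
Reagents that add atoms: tert-butyl(chloro)diphenylsilane, CC(C)(C)[Si](Cl)(c1ccccc1)c1ccccc1
Why: Standard silylation; the acid-stable TBDPS ether masks the C6 hydroxyl until the last step.

Step 6
Reactants: 10 (5S)-5-({[tert-butyl(diphenyl)silyl]oxy}methyl)-4,4-dimethylcyclohex-2-en-1-one; 11 formaldehyde
Product: 13 (5S,6R)-5-({[tert-butyl(diphenyl)silyl]oxy}methyl)-6-(hydroxymethyl)-4,4-dimethylcyclohex-2-en-1-one, via silyl dienol ether 12 (not isolated)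
Conditions: LiN(i-Pr)2, THF, −78 °C, then TMSCl; then Sc(OTf)3 (10 mol %), aq. HCHO, THF, rt
Reagents that add atoms: none
Why: C10 is the only enolisable position, so kinetic enolisation and a Mukaiyama aldol with aqueous formaldehyde install C20; the trans C10 configuration formed here is erased in step 7.

Step 7
Reactants: 13 (5S,6R)-5-({[tert-butyl(diphenyl)silyl]oxy}methyl)-6-(hydroxymethyl)-4,4-dimethylcyclohex-2-en-1-one; 14 trimethoxymethane
Product: 17 (5R,6S)-5-({[tert-butyl(diphenyl)silyl]oxy}methyl)-6-(dimethoxymethyl)-6-(hydroxymethyl)-4,4-dimethylcyclohex-2-en-1-one, via bis-silyl dienol ether 15 (not isolated), via silyl ether acetal 16 (not isolated)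
Conditions: TMSOTf (3.5 equiv), i-Pr2NEt (3 equiv), CH2Cl2, 0 °C; then 14, −78 to −40 °C; then citric acid, MeOH, 0 °C
Reagents that add atoms: none
Why: Soft enolisation and Mukaiyama-type alkylation by the dimethoxycarbenium ion occur anti to the pseudo-axial C5 side chain (A(1,2) strain), which sets the quaternary C10 with C9 trans and C20 cis to C6; methanolysis then frees the primary alcohol.

**Fragment B (steps 8–14)**

Step 8
Reactants: 18 cyclopent-3-en-1-ylmethanol
Product: 19 4-(chloromethyl)cyclopent-1-ene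
Conditions: PPh3, N-chlorosuccinimide, CH2Cl2, 0 °C to rt
Reagents that add atoms: N-chlorosuccinimide, ClN1C(=O)CCC1=O
Why: Appel-type chlorination of a primary alcohol by SN2 displacement of the oxyphosphonium.

Step 9
Reactants: 19 4-(chloromethyl)cyclopent-1-ene
Product: 20 3-(chloromethyl)pentanedioic acid
Conditions: RuCl3·xH2O (2 mol %), NaIO4 (4.1 equiv), CCl4/MeCN/H2O, rt
Reagents that add atoms: sodium periodate, [Na+].[O-]I(=O)(=O)=O
Why: Catalytic RuO4 (Sharpless conditions) cleaves the ring alkene directly to the prochiral diacid.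

Step 10
Reactants: 20 3-(chloromethyl)pentanedioic acid
Product: 21 4-(chloromethyl)oxane-2,6-dione
Conditions: (CF3CO)2O, CH2Cl2, 0 °C to rt
Reagents that add atoms: none
Why: Mild cyclodehydration through the mixed anhydride gives the meso-type glutaric anhydride without displacing the chloride.

Step 11
Reactants: 21 4-(chloromethyl)oxane-2,6-dione
Product: 22 (3S)-3-(chloromethyl)-5-methoxy-5-oxopentanoic acid
Conditions: (DHQD)2AQN (10 mol %), MeOH (10 equiv), Et2O, −20 °C; cold acidic work-up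
Reagents that add atoms: methanol, CO
Why: Cinchona-alkaloid-catalysed desymmetrising methanolysis of a prochiral anhydride opens one enantiotopic carbonyl and sets the future C13 stereocentre.

Step 12
Reactants: 22 (3S)-3-(chloromethyl)-5-methoxy-5-oxopentanoic acid
Product: 24 (4S)-4-(chloromethyl)oxan-2-one, via hydroxy ester 23 (not isolated)
Conditions: BH3·SMe2, THF, −10 °C to rt; then TsOH (cat.), toluene, rt
Reagents that add atoms: none
Why: Borane reduces the acid chemoselectively in the presence of the ester, and acid-catalysed lactonisation follows; the stereocentre is not involved.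

Step 13
Reactants: 24 (4S)-4-(chloromethyl)oxan-2-one
Product: 25 (3R)-5-bromo-3-(chloromethyl)pentanoic acid
Conditions: HBr (33 % in AcOH), rt
Reagents that add atoms: hydrogen bromide, Br
Why: Acid-promoted SN2 ring opening of the δ-lactone by bromide at the O–CH2 carbon gives the bromo acid; the primary chloride is inert (the descriptor changes only by priority).

Step 14
Reactants: 25 (3R)-5-bromo-3-(chloromethyl)pentanoic acid; 26 tert-butyl acetate
Product: 29 tert-butyl (5R)-7-bromo-5-(chloromethyl)-3-oxoheptanoate, via acid chloride 27 (not isolated), via lithium enolate 28 (not isolated)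
Conditions: 25, (COCl)2, DMF (cat.), CH2Cl2, 0 °C to rt; 26, LiN(i-Pr)2, THF, −78 °C; add 27 to 28 (3 equiv), −78 °C; NH4Cl (aq)
Reagents that add atoms: none
Why: Crossed Claisen acylation of the ester enolate by the acid chloride is fast at −78 °C, where the primary halides do not alkylate the enolate.

**Union and endgame (steps 15–19)**

Step 15
Reactants: 17 (5R,6S)-5-({[tert-butyl(diphenyl)silyl]oxy}methyl)-6-(dimethoxymethyl)-6-(hydroxymethyl)-4,4-dimethylcyclohex-2-en-1-one; 29 tert-butyl (5R)-7-bromo-5-(chloromethyl)-3-oxoheptanoate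
Product: 31 [(1S,6R)-6-({[tert-butyl(diphenyl)silyl]oxy}methyl)-1-(dimethoxymethyl)-5,5-dimethyl-2-oxocyclohex-3-en-1-yl]methyl (5R)-7-bromo-5-(chloromethyl)-3-oxoheptanoate, via acylketene 30 (not isolated)
Conditions: toluene, 110 °C, N2 stream
Reagents that add atoms: none
Why: Thermal transacetoacetylation; the tert-butyl β-keto ester loses tert-butanol to an acylketene that acylates the hindered neopentyl alcohol under neutral conditions.

Step 16
Reactants: 31 (the β-keto ester of step 15)
Product: 33 (6S,11R)-4-[(3R)-5-bromo-3-(chloromethyl)pentanoyl]-11-({[tert-butyl(diphenyl)silyl]oxy}methyl)-10,10-dimethyl-2-oxaspiro[5.5]undeca-4,8-diene-3,7-dione, via keto ester aldehyde 32 (not isolated)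
Conditions: TFA/H2O (9:1), CH2Cl2, 0 °C; then piperidine (0.2 equiv), AcOH (0.2 equiv), benzene, 4 Å MS, rt
Reagents that add atoms: none
Why: Acetal hydrolysis unmasks the C9 aldehyde, and intramolecular Knoevenagel condensation with the β-keto ester closes the six-membered α-acyl-α,β-unsaturated lactone (C8=C9); no stereocentre is formed.

Step 17
Reactants: 33 (the spiro alkylidene keto lactone of step 16)
Product: 35 6-O-TBDPS ether of (5R,8S,9S,10S,13R)-6-hydroxy-1,15-dioxo-17-nor-6,7-secokaur-2-en-7,20-olide, via manganese enolate 34 (not isolated)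
Conditions: NiBr2(dme) (10 mol %), 4,4′-di-tert-butyl-2,2′-bipyridine (12 mol %), Mn powder (3 equiv), DMA (0.01 M), 35 °C; then NaI (2 equiv), 70 °C
Reagents that add atoms: none
Why: Proposed new method: low-valent nickel abstracts bromine from the primary bromide, the C11 radical adds 7-endo to C9 of the doubly activated alkene on the face anti to the bulky C5 side of ring A (sets C9), the captodative C8 radical is reduced to the manganese enolate, and this displaces the tethered chloride (iodide exchange) to form C8–C14, with the C13 centre forcing the bridged bicyclo[3.2.1]octane geometry (sets C8); the closest known reactions are nickel-catalysed reductive conjugate addition of alkyl halides to enones and nickel/zinc-mediated Giese additions.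

Step 18
Reactants: 35 (the tetracyclic keto lactone of step 17); 11 formaldehyde
Product: 37 6-O-TBDPS ether of (5R,8S,9S,10S,13R,16R)-6,17-dihydroxy-1,15-dioxo-6,7-secokaur-2-en-7,20-olide, via lithium enolate 36 (not isolated)
Conditions: LiN(i-Pr)2 (1.1 equiv), THF, −78 °C; then monomeric CH2O in THF, −78 °C; AcOH quench
Reagents that add atoms: none
Why: C16 is the only enolisable carbon (C8 and C10 are quaternary, C2 is vinylic), and the aldol addition to formaldehyde takes place on the exo face of the two-carbon bridge, away from the three-carbon bridge, which sets C16 as R.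

Step 19
Reactants: 37 (the silyl ether of step 18)
Product: 38 (5R,8S,9S,10S,13R,16R)-6,17-dihydroxy-1,15-dioxo-6,7-secokaur-2-en-7,20-olide (CNP0505075.1)
Conditions: HF·pyridine, pyridine/THF, 0 °C to rt
Reagents that add atoms: none
Why: Buffered fluoride desilylation frees the C6 alcohol without retro-aldol or dehydration of the β-hydroxy ketone.

**Compound list**

1 | 2-methylpropanal | CC(C)C=O | starting material
2 | but-3-en-2-one | CC(=O)C=C | starting material
3 | 2,2-dimethyl-5-oxohexanal | CC(=O)CCC(C)(C)C=O | intermediate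
4 | 4,4-dimethylcyclohex-2-en-1-one | CC1(C)C=CC(=O)CC1 | intermediate
5 | 4,4-dimethylcyclohexa-2,5-dien-1-one | CC1(C)C=CC(=O)C=C1 | intermediate
6 | potassium ethenyltrifluoroborate | [K+].F[B-](F)(F)C=C | starting material
7 | (5R)-5-ethenyl-4,4-dimethylcyclohex-2-en-1-one | CC1(C)C=CC(=O)C[C@@H]1C=C | intermediate
8 | (1S)-2,2-dimethyl-5-oxocyclohex-3-ene-1-carbaldehyde | CC1(C)C=CC(=O)C[C@@H]1C=O | intermediate
9 | (5S)-5-(hydroxymethyl)-4,4-dimethylcyclohex-2-en-1-one | CC1(C)C=CC(=O)C[C@@H]1CO | intermediate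
10 | (5S)-5-({[tert-butyl(diphenyl)silyl]oxy}methyl)-4,4-dimethylcyclohex-2-en-1-one | CC1(C)C=CC(=O)C[C@@H]1CO[Si](c2ccccc2)(c3ccccc3)C(C)(C)C | intermediate
11 | formaldehyde | C=O | starting material
12 | tert-butyl({(1S)-6,6-dimethyl-3-[(trimethylsilyl)oxy]cyclohexa-2,4-dien-1-yl}methoxy)diphenylsilane | CC1(C)C=CC(O[Si](C)(C)C)=C[C@@H]1CO[Si](c2ccccc2)(c3ccccc3)C(C)(C)C | intermediate
13 | (5S,6R)-5-({[tert-butyl(diphenyl)silyl]oxy}methyl)-6-(hydroxymethyl)-4,4-dimethylcyclohex-2-en-1-one | CC1(C)C=CC(=O)[C@@H](CO)[C@@H]1CO[Si](c2ccccc2)(c3ccccc3)C(C)(C)C | intermediate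
14 | trimethoxymethane | COC(OC)OC | starting material
15 | tert-butyl({(1R)-6,6-dimethyl-3-[(trimethylsilyl)oxy]-2-{[(trimethylsilyl)oxy]methyl}cyclohexa-2,4-dien-1-yl}methoxy)diphenylsilane | CC1(C)C=CC(O[Si](C)(C)C)=C(CO[Si](C)(C)C)[C@@H]1CO[Si](c2ccccc2)(c3ccccc3)C(C)(C)C | intermediate
16 | (5R,6S)-5-({[tert-butyl(diphenyl)silyl]oxy}methyl)-6-(dimethoxymethyl)-4,4-dimethyl-6-{[(trimethylsilyl)oxy]methyl}cyclohex-2-en-1-one | CC1(C)C=CC(=O)[C@](C(OC)OC)(CO[Si](C)(C)C)[C@@H]1CO[Si](c2ccccc2)(c3ccccc3)C(C)(C)C | intermediate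
17 | (5R,6S)-5-({[tert-butyl(diphenyl)silyl]oxy}methyl)-6-(dimethoxymethyl)-6-(hydroxymethyl)-4,4-dimethylcyclohex-2-en-1-one (fragment A) | CC1(C)C=CC(=O)[C@](C(OC)OC)(CO)[C@@H]1CO[Si](c2ccccc2)(c3ccccc3)C(C)(C)C | intermediate
18 | cyclopent-3-en-1-ylmethanol | OCC1CC=CC1 | starting material
19 | 4-(chloromethyl)cyclopent-1-ene | ClCC1CC=CC1 | intermediate
20 | 3-(chloromethyl)pentanedioic acid | OC(=O)CC(CCl)CC(=O)O | intermediate
21 | 4-(chloromethyl)oxane-2,6-dione | O=C1CC(CCl)CC(=O)O1 | intermediate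
22 | (3S)-3-(chloromethyl)-5-methoxy-5-oxopentanoic acid | ClC[C@@H](CC(=O)O)CC(=O)OC | intermediate
23 | methyl (3S)-3-(chloromethyl)-5-hydroxypentanoate | ClC[C@@H](CCO)CC(=O)OC | intermediate
24 | (4S)-4-(chloromethyl)oxan-2-one | ClC[C@H]1CCOC(=O)C1 | intermediate
25 | (3R)-5-bromo-3-(chloromethyl)pentanoic acid | ClC[C@@H](CCBr)CC(=O)O | intermediate
26 | tert-butyl acetate | CC(=O)OC(C)(C)C | starting material
27 | (3R)-5-bromo-3-(chloromethyl)pentanoyl chloride | ClC[C@@H](CCBr)CC(=O)Cl | intermediate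
28 | lithium 1-tert-butoxyethen-1-olate | [Li+].[O-]C(=C)OC(C)(C)C | intermediate
29 | tert-butyl (5R)-7-bromo-5-(chloromethyl)-3-oxoheptanoate (fragment B) | ClC[C@@H](CCBr)CC(=O)CC(=O)OC(C)(C)C | intermediate
30 | (5R)-7-bromo-5-(chloromethyl)hept-1-ene-1,3-dione (acylketene) | ClC[C@@H](CCBr)CC(=O)C=C=O | intermediate
31 | [(1S,6R)-6-({[tert-butyl(diphenyl)silyl]oxy}methyl)-1-(dimethoxymethyl)-5,5-dimethyl-2-oxocyclohex-3-en-1-yl]methyl (5R)-7-bromo-5-(chloromethyl)-3-oxoheptanoate | CC1(C)C=CC(=O)[C@](C(OC)OC)(COC(=O)CC(=O)C[C@@H](CCl)CCBr)[C@@H]1CO[Si](c2ccccc2)(c3ccccc3)C(C)(C)C | intermediate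
32 | [(1S,6R)-6-({[tert-butyl(diphenyl)silyl]oxy}methyl)-1-formyl-5,5-dimethyl-2-oxocyclohex-3-en-1-yl]methyl (5R)-7-bromo-5-(chloromethyl)-3-oxoheptanoate | CC1(C)C=CC(=O)[C@](C=O)(COC(=O)CC(=O)C[C@@H](CCl)CCBr)[C@@H]1CO[Si](c2ccccc2)(c3ccccc3)C(C)(C)C | intermediate
33 | (6S,11R)-4-[(3R)-5-bromo-3-(chloromethyl)pentanoyl]-11-({[tert-butyl(diphenyl)silyl]oxy}methyl)-10,10-dimethyl-2-oxaspiro[5.5]undeca-4,8-diene-3,7-dione | CC1(C)C=CC(=O)[C@]2(COC(=O)C(C(=O)C[C@@H](CCl)CCBr)=C2)[C@@H]1CO[Si](c3ccccc3)(c4ccccc4)C(C)(C)C | intermediate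
34 | manganese bromide enolate (C8=C15–O) of the C9–C11 cyclised keto lactone, chloride at C14 intact (C5 R, C9 S, C10 S, C13 S) | CC1(C)C=CC(=O)[C@]2(COC(=O)C3=C([O-])C[C@@H](CCl)CC[C@H]32)[C@@H]1CO[Si](c4ccccc4)(c5ccccc5)C(C)(C)C.[Mn+2].[Br-] | intermediate
35 | 6-O-TBDPS ether of (5R,8S,9S,10S,13R)-6-hydroxy-1,15-dioxo-17-nor-6,7-secokaur-2-en-7,20-olide | CC1(C)C=CC(=O)[C@]2(COC(=O)[C@@]34C[C@@H](CC[C@H]32)CC4=O)[C@@H]1CO[Si](c5ccccc5)(c6ccccc6)C(C)(C)C | intermediate
36 | lithium C15(O)=C16 enolate of 35 | CC1(C)C=CC(=O)[C@]2(COC(=O)[C@@]34C[C@@H](CC[C@H]32)C=C4[O-])[C@@H]1CO[Si](c5ccccc5)(c6ccccc6)C(C)(C)C.[Li+] | intermediate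
37 | 6-O-TBDPS ether of (5R,8S,9S,10S,13R,16R)-6,17-dihydroxy-1,15-dioxo-6,7-secokaur-2-en-7,20-olide | CC1(C)C=CC(=O)[C@]2(COC(=O)[C@@]34C[C@@H](CC[C@H]32)[C@H](CO)C4=O)[C@@H]1CO[Si](c5ccccc5)(c6ccccc6)C(C)(C)C | intermediate
38 | (5R,8S,9S,10S,13R,16R)-6,17-dihydroxy-1,15-dioxo-6,7-secokaur-2-en-7,20-olide (CNP0505075.1) | CC1(C)C=CC(=O)[C@]2(COC(=O)[C@@]34C[C@@H](CC[C@H]32)[C@H](CO)C4=O)[C@@H]1CO | target

**Totals**

Total step count: 19. Longest linear sequence: 12 steps (steps 1–7 then 15–19; the fragment B line, steps 8–14 then 15–19, is equally long).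

**Three steps most likely to fail**

Step 17 (the proposed nickel annulation). The 7-endo radical addition may lose to reduction of the alkylidene, or the enolate may not alkylate under the reductive conditions. The fallback uses known tin-mediated radical chain chemistry and a separate ionic ring closure, and sets out from 33. Bu3SnH (1.3 equiv) and AIBN are added by syringe pump to a 5 mM benzene solution at 80 °C. The same 7-endo Giese cyclisation then gives the neutral cyclised β-keto lactone (C8–H, chloride intact) F1, which is isolated. K2CO3 and NaI in DMF at 50 °C then close C8–C14 by intramolecular enolate alkylation, and the route is rejoined at 35.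

Step 3 (desymmetrising vinylation of the hindered dienone). Risks are low conversion at the neopentyl β-carbon and a second addition. The fallback sets out from mono-enone 4, which has a single acceptor. The same Rh/(R)-BINAP addition of 6 gives (3R)-3-ethenyl-4,4-dimethylcyclohexan-1-one F2. Kinetic enolisation away from the branched side (LiN(i-Pr)2, TMSCl, THF, −78 °C) gives {[(5R)-5-ethenyl-4,4-dimethylcyclohex-1-en-1-yl]oxy}trimethylsilane F3. Saegusa–Ito oxidation (Pd(OAc)2, MeCN, rt) restores the enone, and the route is rejoined at 7.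

Step 7 (quaternary C10 by orthoformate alkylation of a β-silyloxy dienol ether). Risks are elimination of the silyloxy group and low reactivity at the tetrasubstituted carbon. The fallback installs C9 as a second hydroxymethyl group and oxidises it, and sets out from 13.
- TBSCl and imidazole give (5S,6R)-6-({[tert-butyl(dimethyl)silyl]oxy}methyl)-5-({[tert-butyl(diphenyl)silyl]oxy}methyl)-4,4-dimethylcyclohex-2-en-1-one F4.
- TMSOTf and Et3N give its trimethylsilyl dienol ether F5.
- Sc(OTf)3 and aqueous formaldehyde, again anti to the C5 side chain, give (5R,6R)-6-({[tert-butyl(dimethyl)silyl]oxy}methyl)-5-({[tert-butyl(diphenyl)silyl]oxy}methyl)-6-(hydroxymethyl)-4,4-dimethylcyclohex-2-en-1-one F6.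
- Dess–Martin periodinane gives (1S,6R)-1-({[tert-butyl(dimethyl)silyl]oxy}methyl)-6-({[tert-butyl(diphenyl)silyl]oxy}methyl)-5,5-dimethyl-2-oxocyclohex-3-ene-1-carbaldehyde F7.
- HC(OMe)3, PPTS and MeOH give (5R,6S)-6-({[tert-butyl(dimethyl)silyl]oxy}methyl)-5-({[tert-butyl(diphenyl)silyl]oxy}methyl)-6-(dimethoxymethyl)-4,4-dimethylcyclohex-2-en-1-one F8.
- Camphorsulfonic acid in MeOH at 0 °C removes only the primary TBS ether, and the route is rejoined at 17.

**Further compounds**

F1 | step 17 | cyclised β-keto lactone, C9–C11 bonded, C8–H (epimers), chloride at C14 intact, 6-O-TBDPS | CC1(C)C=CC(=O)[C@]2(COC(=O)C3C(=O)C[C@@H](CCl)CC[C@H]32)[C@@H]1CO[Si](c4ccccc4)(c5ccccc5)C(C)(C)C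
F2 | step 3 | (3R)-3-ethenyl-4,4-dimethylcyclohexan-1-one | CC1(C)CCC(=O)C[C@@H]1C=C
F3 | step 3 | {[(5R)-5-ethenyl-4,4-dimethylcyclohex-1-en-1-yl]oxy}trimethylsilane | CC1(C)CC=C(O[Si](C)(C)C)C[C@@H]1C=C
F4 | step 7 | (5S,6R)-6-({[tert-butyl(dimethyl)silyl]oxy}methyl)-5-({[tert-butyl(diphenyl)silyl]oxy}methyl)-4,4-dimethylcyclohex-2-en-1-one | CC1(C)C=CC(=O)[C@@H](CO[Si](C)(C)C(C)(C)C)[C@@H]1CO[Si](c2ccccc2)(c3ccccc3)C(C)(C)C
F5 | step 7 | trimethylsilyl dienol ether of F4 | CC1(C)C=CC(O[Si](C)(C)C)=C(CO[Si](C)(C)C(C)(C)C)[C@@H]1CO[Si](c2ccccc2)(c3ccccc3)C(C)(C)C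
F6 | step 7 | (5R,6R)-6-({[tert-butyl(dimethyl)silyl]oxy}methyl)-5-({[tert-butyl(diphenyl)silyl]oxy}methyl)-6-(hydroxymethyl)-4,4-dimethylcyclohex-2-en-1-one | CC1(C)C=CC(=O)[C@](CO)(CO[Si](C)(C)C(C)(C)C)[C@@H]1CO[Si](c2ccccc2)(c3ccccc3)C(C)(C)C
F7 | step 7 | (1S,6R)-1-({[tert-butyl(dimethyl)silyl]oxy}methyl)-6-({[tert-butyl(diphenyl)silyl]oxy}methyl)-5,5-dimethyl-2-oxocyclohex-3-ene-1-carbaldehyde | CC1(C)C=CC(=O)[C@](C=O)(CO[Si](C)(C)C(C)(C)C)[C@@H]1CO[Si](c2ccccc2)(c3ccccc3)C(C)(C)C
F8 | step 7 | (5R,6S)-6-({[tert-butyl(dimethyl)silyl]oxy}methyl)-5-({[tert-butyl(diphenyl)silyl]oxy}methyl)-6-(dimethoxymethyl)-4,4-dimethylcyclohex-2-en-1-one | CC1(C)C=CC(=O)[C@](C(OC)OC)(CO[Si](C)(C)C(C)(C)C)[C@@H]1CO[Si](c2ccccc2)(c3ccccc3)C(C)(C)C
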